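**The invariant.** Each proposed step turns one form into another, so the fractions of the charge held by the forms add to one at any moment, with crystals counted inside target. We therefore reckon in fractions of the charge.

| flask | substrate | remark | time |
|---|---|---|---|
| east | 0.56 M | run made earlier |  |
| north-east | 0.88 M | run made earlier |  |
| flask | 0.40 M |  | 40 min |

| run | time / min | target / % | crystals / % |
|---|---|---|---|
| east | 3.00 | 11.6 | 2.9 |
| east | 6.00 | 20.6 | 9.4 |
| east | 12.0 | 32.4 | 22.8 |
| east | 20.0 | 43.9 | 37.3 |
| east | 40.0 | 58.4 | 54.6 |
| north-east | 8.00 | 25.8 | 14.9 |
| north-east | 15.0 | 38.2 | 29.0 |
| north-east | 25.0 | 48.8 | 43.4 |
| north-east | 30.0 | 52.4 | 48.6 |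
| north-east | 40.0 | 59.3 | 55.6 |

(standard deviation of a reading: 0.5 percentage points)

1. target and crystals together at 40 min, in percent of the substrate charged
2. concentration of target in solution at 40 min, in percent of saturation

- for target the crystals are counted in
- as a solid, counted per litre of solution: crystals
- what was read earlier has a scatter of 0.5 percentage points, one standard deviation
- steps that have been proposed: crystals <-> target; substrate <-> target; substrate <-> isomer of the product; substrate <-> dormant form; substrate <-> third isomer

**Main step.** Suppose substrate goes to target by one first-order step. The first east reading, 11.6% after 3.00 min, gives a rate of 0.0387 /min, hence a half-life of 17.9 min. This picture puts target at 78.7% at 40 min, but the east run reads less, 58.4%, at that time.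

**Side steps.** Now let other steps share the substrate, so that target levels off at a plateau. For an exponential approach, the gain from 20.0 min to 40.0 min over the gain before it is the part of the gap still open at 20.0 min. The east readings give 0.330. These two scattered readings yield a plateau of 65.6% and an approach half-life, the relaxation half-life in which the gap to that plateau halves, of 12.5 min, shorter than the first one. The number falls to the east reading, through which this curve was drawn.

**The rest.** Crystal growth and the way back remain. North-east stands 0.9 percentage points above east at 40 min, with a scatter of 0.5 points on each reading, and a straight line in charge, carried down to the flask, gives our number: 57.9%. Dissolved target at 40 min reads 3.80% in east and 3.70% in north-east, and we commit to no saturation from these.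

**The forecast.** The forecast gives 58% for target and crystals together and 165% of saturation, holding that “formation is essentially first order”.

**The result.** The flask gives 57.6% for target and crystals together and 249% of saturation, and at 40 min its dissolved target is made at 0.800 times the rate at which it is used up, each step taken net.

    crystals ⇌ target, rate k1*(cs1 - [target]) while solid is left; crystals form when [target] > cs1 (solubility = 5.90 mM, k = 0.240 /min)
    substrate ⇌ target (K = 0.550, k = 0.0480 /min)
    substrate ⇌ isomer of the product (K = 3.20, k = 0.00220 /min)
    substrate ⇌ dormant form (K = 7.40, k = 0.00810 /min)
    substrate ⇌ third isomer (K = 1.10, k = 0.00660 /min)

**Second use.** With 12.5 min and the plateau read from east, the curve puts the flask at 64.8% after 80.0 min, and it holds 65.4% of target and crystals then. For the same flask read at 15.0 min, the curve gives 37.0%, and that flask holds 37.0%.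

The earlier runs and the new flask come from a simulation with made-up constants; the scatter is artificial.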